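**Retrosynthetic overview**

1. The last bond made is the one between the ketone carbon and the methyl-bearing carbon on the pentyl pyranone (ring A). It is formed by an enantioconvergent nickel-catalysed reductive acyl coupling of acid chloride 11 (ring B, S centre already in place) with racemic chloride 20 (ring A).
2. Enabling feature: the sp3 carbon to be joined sits on C2 of 4-pyranone ring A, so its radical is delocalised over C2=C3 and the C4 carbonyl (the O1–C2=C3–C4=O vinylogous ester). This benzylic-type radical should form readily from the chloride and recombine at a chiral nickel centre.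
3. Ring B (ethyl pyranone) is formed first: a diketone dianion is acylated with a Weinreb amide from methyl (R)-3-hydroxy-2-methylpropanoate, and the triketone is cyclodehydrated. Oxidation of CH2OH to COCl turns the chiral-pool centre into the S centre next to the ketone.
4. Ring A (pentyl pyranone) is formed second in a parallel branch: a lactate-derived diketone is acylated as its dianion with a hexanoyl Weinreb amide and cyclodehydrated. The lactate oxygen is then exchanged for chloride.
5. No protecting-group or redox step follows the coupling, so the two labile centres between ketone and pyranone exist only after the final, base-free step.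

Key step: step 15

Assumption: the asymmetric induction known for racemic 1-arylethyl chlorides is taken to hold when ring A replaces the arene. The enantiomer of the ligand is chosen so that the new centre is S; the sense is to be checked on a model chloride.

Assumption: racemic ethyl lactate is sufficient, because the configuration of this centre is erased at the radical stage of step 15.

**Route**

Step 1
Reactants: 1 heptane-3,5-dione
Product: 2 4-methylheptane-3,5-dione
Conditions: MeI (1.05 equiv), K2CO3, acetone, reflux
Reagents that add atoms: iodomethane, CI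
Why: C-alkylation of the stabilised 1,3-diketone enolate (SN2 methylation of an active methylene) should stop at the mono-methyl stage with one equivalent of iodomethane.

Step 2
Reactants: 3 methyl (2R)-3-hydroxy-2-methylpropanoate
Product: 4 methyl (2R)-3-[(tert-butyldimethylsilyl)oxy]-2-methylpropanoate
Conditions: TBSCl, imidazole, DMF, 0 °C to rt
Reagents that add atoms: tert-butyldimethylsilyl chloride, CC(C)(C)[Si](C)(C)Cl
Why: Imidazole-promoted silylation of the primary alcohol (silyl ether formation) does not touch the stereocentre.

Step 3
Reactants: 4 methyl (2R)-3-[(tert-butyldimethylsilyl)oxy]-2-methylpropanoate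
Product: 5 (2R)-3-[(tert-butyldimethylsilyl)oxy]-N-methoxy-N,2-dimethylpropanamide
Conditions: MeNHOMe·HCl, iPrMgCl, THF, −20 to 0 °C
Reagents that add atoms: N,O-dimethylhydroxylamine hydrochloride, Cl.CNOC
Why: Aminolysis of the ester by the chloromagnesium amide (Weinreb amide formation) is fast at low temperature and should leave the α-centre intact.

Step 4
Reactants: 2 4-methylheptane-3,5-dione; 5 (2R)-3-[(tert-butyldimethylsilyl)oxy]-N-methoxy-N,2-dimethylpropanamide
Product: 6 (2R)-1-[(tert-butyldimethylsilyl)oxy]-2,4,6-trimethylnonane-3,5,7-trione (mixture at C4 and C6, keto–enol tautomers)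
Conditions: 2 (1.5 equiv), LiN(iPr)2 (3.1 equiv), THF, −78 to 0 °C; then 5, −78 to −20 °C; aq NH4Cl
Reagents that add atoms: none
Why: Claisen-type acylation of the 1,3-diketone dianion at its terminal carbanion should give the 1,3,5-triketone, because the chelated tetrahedral adduct of the Weinreb amide prevents over-addition and shields the α-centre until the quench.

Step 5
Reactants: 6 (2R)-1-[(tert-butyldimethylsilyl)oxy]-2,4,6-trimethylnonane-3,5,7-trione
Product: 7 2-{(2R)-1-[(tert-butyldimethylsilyl)oxy]propan-2-yl}-6-ethyl-3,5-dimethyl-4H-pyran-4-one
Conditions: PPh3, CCl4, THF, rt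
Reagents that add atoms: none
Why: Cyclodehydration of the 1,3,5-triketone under Appel-type activation (one terminal enol oxygen is activated as its oxyphosphonium and the other closes by addition–elimination) should give the only possible 4-pyranone, with the silyl ether kept in place so that the oxygen cannot cyclise onto the chain.

Step 6
Reactants: 7 2-{(2R)-1-[(tert-butyldimethylsilyl)oxy]propan-2-yl}-6-ethyl-3,5-dimethyl-4H-pyran-4-one
Product: 8 2-ethyl-6-[(2R)-1-hydroxypropan-2-yl]-3,5-dimethyl-4H-pyran-4-one
Conditions: HF·pyridine, THF, 0 °C to rt
Reagents that add atoms: none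
Why: Fluoride-mediated desilylation under mildly acidic conditions should free the primary alcohol without enolising the centre next to the pyranone.

Step 7
Reactants: 8 2-ethyl-6-[(2R)-1-hydroxypropan-2-yl]-3,5-dimethyl-4H-pyran-4-one
Product: 10 (2S)-2-(6-ethyl-3,5-dimethyl-4-oxo-4H-pyran-2-yl)propanoic acid, via aldehyde 9 (not isolated)
Conditions: TEMPO (cat.), PhI(OAc)2 (2.2 equiv), MeCN/H2O, 0 °C to rt; extractive isolation below rt, used at once
Reagents that add atoms: water, O
Why: Oxoammonium (TEMPO/hypervalent iodine) oxidation of the primary alcohol through the aldehyde hydrate to the acid runs without base, so the α-centre should not enolise (the descriptor changes from R to S only by priority).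

Step 8
Reactants: 10 (2S)-2-(6-ethyl-3,5-dimethyl-4-oxo-4H-pyran-2-yl)propanoic acid
Product: 11 (2S)-2-(6-ethyl-3,5-dimethyl-4-oxo-4H-pyran-2-yl)propanoyl chloride
Conditions: 1-chloro-N,N,2-trimethylprop-1-en-1-amine, CH2Cl2, 0 °C; solution used directly
Reagents that add atoms: 1-chloro-N,N,2-trimethylprop-1-en-1-amine, CC(C)=C(Cl)N(C)C
Why: Acid chloride formation with an α-chloroenamine is neutral, with no amine base and no free HCl, which should suppress the ketene pathway that would erase the α-centre.

Step 9
Reactants: 12 ethyl 2-hydroxypropanoate (racemic ethyl lactate)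
Product: 13 ethyl 2-[(tert-butyldimethylsilyl)oxy]propanoate (racemic)
Conditions: TBSCl, imidazole, DMF, 0 °C to rt
Reagents that add atoms: tert-butyldimethylsilyl chloride, CC(C)(C)[Si](C)(C)Cl
Why: Imidazole-promoted silylation (silyl ether formation) masks the hydroxyl group for the enolate steps that follow.

Step 10
Reactants: 14 pentan-3-one; 13 ethyl 2-[(tert-butyldimethylsilyl)oxy]propanoate
Product: 15 2-[(tert-butyldimethylsilyl)oxy]-4-methylheptane-3,5-dione (stereoisomer and tautomer mixture)
Conditions: 14 (2.2 equiv), LiN(iPr)2 (2.2 equiv), THF, −78 °C; then 13, −78 °C to rt; aq NH4Cl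
Reagents that add atoms: none
Why: Crossed Claisen condensation of the lithium enolate of the symmetrical ketone with the non-enolising-prone silyloxy ester should give the 1,3-diketone, the second equivalent of enolate taking up the acidic product.

Step 11
Reactants: 15 2-[(tert-butyldimethylsilyl)oxy]-4-methylheptane-3,5-dione; 16 N-methoxy-N-methylhexanamide
Product: 17 2-[(tert-butyldimethylsilyl)oxy]-4,6-dimethyldodecane-3,5,7-trione (stereoisomer and tautomer mixture)
Conditions: LiN(iPr)2 (2.2 equiv), THF, −78 to 0 °C; then 16, −78 to −20 °C; aq NH4Cl
Reagents that add atoms: none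
Why: Claisen-type acylation of the diketone dianion should extend the chain on the ethyl side only, because the second deprotonation takes the ethyl CH2 and not the hindered silyloxy-bearing methine.

Step 12
Reactants: 17 2-[(tert-butyldimethylsilyl)oxy]-4,6-dimethyldodecane-3,5,7-trione
Product: 18 2-{1-[(tert-butyldimethylsilyl)oxy]ethyl}-3,5-dimethyl-6-pentyl-4H-pyran-4-one (racemic)
Conditions: PPh3, CCl4, THF, rt
Reagents that add atoms: none
Why: Appel-type cyclodehydration of the 1,3,5-triketone should give the single possible 4-pyranone, with the pentyl and the oxygenated ethyl arm placed at C6 and C2 by construction and the silyl ether blocking furanone formation.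

Step 13
Reactants: 18 2-{1-[(tert-butyldimethylsilyl)oxy]ethyl}-3,5-dimethyl-6-pentyl-4H-pyran-4-one
Product: 19 2-(1-hydroxyethyl)-3,5-dimethyl-6-pentyl-4H-pyran-4-one (racemic)
Conditions: HF·pyridine, THF, 0 °C to rt
Reagents that add atoms: none
Why: Fluoride-mediated desilylation should give the secondary alcohol, which is stable to the acidic medium because a cation next to the electron-poor pyranone is disfavoured.

Step 14
Reactants: 19 2-(1-hydroxyethyl)-3,5-dimethyl-6-pentyl-4H-pyran-4-one
Product: 20 2-(1-chloroethyl)-3,5-dimethyl-6-pentyl-4H-pyran-4-one (racemic)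
Conditions: PPh3, CCl4, CH2Cl2, 0 °C to rt
Reagents that add atoms: tetrachloromethane, ClC(Cl)(Cl)Cl
Why: Appel chlorination (SN2 displacement of the oxyphosphonium by chloride) should convert the activated secondary alcohol into the chloride under neutral conditions; its configuration is irrelevant.

Step 15
Reactants: 11 (2S)-2-(6-ethyl-3,5-dimethyl-4-oxo-4H-pyran-2-yl)propanoyl chloride (1.3 equiv); 20 2-(1-chloroethyl)-3,5-dimethyl-6-pentyl-4H-pyran-4-one (racemic, 1.0 equiv)
Product: 21 (2S,4S)-2-(6-ethyl-3,5-dimethyl-4-oxo-4H-pyran-2-yl)-4-(3,5-dimethyl-4-oxo-6-pentyl-4H-pyran-2-yl)pentan-3-one (target)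
Conditions: NiCl2(dme) (10 mol %), Ph-BOX [2,2'-(propane-2,2-diyl)bis(4-phenyl-4,5-dihydrooxazole)] (22 mol %, whichever enantiomer leads to the 2S,4S ketone), Mn powder (3 equiv), 2,6-dimethylbenzoic acid (0.75 equiv), 3 Å MS, DMA/THF (3:7), 20 °C
Reagents that add atoms: none
Why: Proposed new method: this is a nickel-catalysed enantioconvergent reductive cross-electrophile acyl coupling, in which zerovalent nickel (from NiCl2(dme) and zerovalent manganese) adds oxidatively to the C–Cl bond of 11, a monovalent nickel species abstracts chlorine from racemic 20 to give the planar 1-(pyranon-2-yl)ethyl radical delocalised over C2=C3–C4=O of ring A, the bis(oxazoline) acyl nickel complex captures this radical, and reductive elimination from trivalent nickel forms the ketone C–C bond. The closest known reaction type is the nickel/bis(oxazoline)-catalysed asymmetric reductive coupling of acid chlorides with racemic secondary benzylic chlorides, extended here to a pyranone-stabilised (vinylogous α-chloro carbonyl) chloride and to an acid chloride that carries a stereocentre at its α-carbon. No ring is closed. The new stereocentre is set by the chiral ligand at the radical-capture and reductive-elimination stage, so both enantiomers of 20 should converge on S, while the S centre of 11 is a spectator because only its C–Cl bond reacts. The step needs cross-coupling over homo-coupling and no enolisation at either centre between ketone and pyranone; the first should be secured by the two distinct activation modes (two-electron oxidative addition of the acyl chloride against halogen abstraction from the weaker secondary C–Cl bond), the second by the base-free, weakly acidic medium at 20 °C and by the fact that the product is formed in the last step.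

**Compound list**

1 | heptane-3,5-dione | CCC(=O)CC(=O)CC | starting material
2 | 4-methylheptane-3,5-dione | CCC(=O)C(C)C(=O)CC | intermediate
3 | methyl (2R)-3-hydroxy-2-methylpropanoate | OC[C@@H](C)C(=O)OC | starting material
4 | methyl (2R)-3-[(tert-butyldimethylsilyl)oxy]-2-methylpropanoate | CC(C)(C)[Si](C)(C)OC[C@@H](C)C(=O)OC | intermediate
5 | (2R)-3-[(tert-butyldimethylsilyl)oxy]-N-methoxy-N,2-dimethylpropanamide | CC(C)(C)[Si](C)(C)OC[C@@H](C)C(=O)N(C)OC | intermediate
6 | (2R)-1-[(tert-butyldimethylsilyl)oxy]-2,4,6-trimethylnonane-3,5,7-trione | CC(C)(C)[Si](C)(C)OC[C@@H](C)C(=O)C(C)C(=O)C(C)C(=O)CC | intermediate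
7 | 2-{(2R)-1-[(tert-butyldimethylsilyl)oxy]propan-2-yl}-6-ethyl-3,5-dimethyl-4H-pyran-4-one | CC(C)(C)[Si](C)(C)OC[C@@H](C)c1oc(CC)c(C)c(=O)c1C | intermediate
8 | 2-ethyl-6-[(2R)-1-hydroxypropan-2-yl]-3,5-dimethyl-4H-pyran-4-one | OC[C@@H](C)c1oc(CC)c(C)c(=O)c1C | intermediate
9 | (2S)-2-(6-ethyl-3,5-dimethyl-4-oxo-4H-pyran-2-yl)propanal | O=C[C@@H](C)c1oc(CC)c(C)c(=O)c1C | intermediate
10 | (2S)-2-(6-ethyl-3,5-dimethyl-4-oxo-4H-pyran-2-yl)propanoic acid | OC(=O)[C@@H](C)c1oc(CC)c(C)c(=O)c1C | intermediate
11 | (2S)-2-(6-ethyl-3,5-dimethyl-4-oxo-4H-pyran-2-yl)propanoyl chloride | ClC(=O)[C@@H](C)c1oc(CC)c(C)c(=O)c1C | intermediate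
12 | ethyl 2-hydroxypropanoate (racemic) | CC(O)C(=O)OCC | starting material
13 | ethyl 2-[(tert-butyldimethylsilyl)oxy]propanoate (racemic) | CCOC(=O)C(C)O[Si](C)(C)C(C)(C)C | intermediate
14 | pentan-3-one | CCC(=O)CC | starting material
15 | 2-[(tert-butyldimethylsilyl)oxy]-4-methylheptane-3,5-dione | CCC(=O)C(C)C(=O)C(C)O[Si](C)(C)C(C)(C)C | intermediate
16 | N-methoxy-N-methylhexanamide | CCCCCC(=O)N(C)OC | starting material
17 | 2-[(tert-butyldimethylsilyl)oxy]-4,6-dimethyldodecane-3,5,7-trione | CCCCCC(=O)C(C)C(=O)C(C)C(=O)C(C)O[Si](C)(C)C(C)(C)C | intermediate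
18 | 2-{1-[(tert-butyldimethylsilyl)oxy]ethyl}-3,5-dimethyl-6-pentyl-4H-pyran-4-one (racemic) | CCCCCc1oc(C(C)O[Si](C)(C)C(C)(C)C)c(C)c(=O)c1C | intermediate
19 | 2-(1-hydroxyethyl)-3,5-dimethyl-6-pentyl-4H-pyran-4-one (racemic) | CCCCCc1oc(C(C)O)c(C)c(=O)c1C | intermediate
20 | 2-(1-chloroethyl)-3,5-dimethyl-6-pentyl-4H-pyran-4-one (racemic) | CCCCCc1oc(C(C)Cl)c(C)c(=O)c1C | intermediate
21 | (2S,4S)-2-(6-ethyl-3,5-dimethyl-4-oxo-4H-pyran-2-yl)-4-(3,5-dimethyl-4-oxo-6-pentyl-4H-pyran-2-yl)pentan-3-one | CCCCCc1oc([C@H](C)C(=O)[C@@H](C)c2oc(CC)c(C)c(=O)c2C)c(C)c(=O)c1C | target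

**Step count and risks**

Total step count: 15. Longest linear sequence: 8 steps (steps 2, 3, 4, 5, 6, 7, 8 and 15, from compound 3 to compound 21).

The three steps most likely to fail:

Step 15 (bears the label). The pyranone-stabilised radical may dimerise before capture, the acyl nickel species may lose CO, the acid chloride may lose its α-configuration through a ketene, and facial discrimination may be poor with a pyranone in place of an arene. The fallback uses known chemistry at the alcohol oxidation level and sets out from alcohol 8 and chloride 20. Dess–Martin oxidation of 8 would give aldehyde 9, this time isolated and used crude at once. A Nozaki–Hiyama-type addition of 20 to 9 mediated by divalent chromium (CrCl2, catalytic LiI, THF, 0 °C) would give the secondary alcohol F1. Its Dess–Martin oxidation would give ketone 21, where the fallback rejoins the route. The configuration at the carbon on ring A would then rest on Felkin–Anh addition to the α-branched aldehyde together with the anti preference of the chromium reagent, and the isomers would be separated by chromatography.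

Step 8. The α-centre may be lost by enolisation or ketene formation during or after chlorination, the free acid may decarboxylate, and the chlorinating agent may attack the pyranone carbonyl. The fallback avoids the acid chloride and sets out from acid 10. A Mukaiyama redox condensation (2,2'-dipyridyl disulfide, PPh3, MeCN, rt) would give the isolable S-(pyridin-2-yl) thioester F2, which has no base-free route to a ketene. Nickel-catalysed reductive coupling of F2 with chloride 20 (NiBr2(dme), the same bis(oxazoline) ligand in the enantiomeric form that furnishes the drawn configuration, Zn powder, DMA, rt) would give ketone 21 directly, so the route is rejoined at 21 without passing through 11.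

Step 4. Second deprotonation of diketone 2 may be incomplete, proton transfer from the amide to the dianion may compete with addition, and O-acylation may occur. The fallback replaces the acylation by an aldol/oxidation pair and sets out from ester 4 and diketone 2. Reduction of 4 with iBu2AlH (CH2Cl2, −78 °C) would give the aldehyde F3. Aldol addition of the dilithio dianion of 2 to F3 (THF, −78 °C) would give the β-hydroxy diketone F4. Dess–Martin oxidation of F4 would give triketone 6, where the route is rejoined.

**Further compounds**

F1 | step 15 | 2-ethyl-6-[(2R,4R)-3-hydroxy-4-(3,5-dimethyl-4-oxo-6-pentyl-4H-pyran-2-yl)pentan-2-yl]-3,5-dimethyl-4H-pyran-4-one (carbinol epimers) | CCCCCc1oc([C@H](C)C(O)[C@@H](C)c2oc(CC)c(C)c(=O)c2C)c(C)c(=O)c1C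
F2 | step 8 | S-(pyridin-2-yl) (2S)-2-(6-ethyl-3,5-dimethyl-4-oxo-4H-pyran-2-yl)propanethioate | O=C(Sc1ccccn1)[C@@H](C)c1oc(CC)c(C)c(=O)c1C
F3 | step 4 | (2R)-3-[(tert-butyldimethylsilyl)oxy]-2-methylpropanal | CC(C)(C)[Si](C)(C)OC[C@@H](C)C=O
F4 | step 4 | (2R)-1-[(tert-butyldimethylsilyl)oxy]-3-hydroxy-2,4,6-trimethylnonane-5,7-dione (mixture at C3, C4 and C6) | CC(C)(C)[Si](C)(C)OC[C@@H](C)C(O)C(C)C(=O)C(C)C(=O)CC
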